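Ring A of the target, O–Cb–Cc–Ca–C3A=C4A (Ca: isobutenyl CH; Cc: fusion CH on quinolone B; Cb: fusion OCH beside CMe2), can be read as the [4+2] union of the oxadiene O=C4A–C3A=Ca of ring-opened N-methylflindersine with the pyran C3–C4 bond of a second N-methylflindersine (ring B). The oxygen, however, sits on C3 and the carbon on C4, against that alkene's innate polarity. The route therefore cuts Ca–Cc and O–Cb and oxidizes one half to its 3-ketone, whose enol has the needed polarity. A chiral phosphoric acid joins this ketone to the oxadiene released from the pyran, making the Ca–Cc bond, both its stereocentres and ring A (as hemiketal) at once; ketone reduction and SNAr reclosure finish.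

Key step: step 4

Labels: quinolone A is the quinolone whose C3A carries Ca and whose C4A oxygen lies in ring A; quinolone B is fused to the CMe2 pyran (ring B: O–CMe2–Cb–Cc–C3B=C4B); locants C2–C4 are those of the N-methylflindersine pyran (C2 = CMe2). For the ring-opened oxadiene, E and Z refer to the exocyclic C3A=Ca bond: in the E form the isobutenyl group is syn to the C4 ketone (the only geometry that can close to the pyran), in the Z form it is anti to it (the geometry that can react as a heterodiene with its terminal substituent turned outward).

Assumption: the sense of induction of the phosphoric acid on this oxadiene cannot be predicted with confidence; the acid is taken as the enantiomer giving (R) at Ca.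

Remark: the hemiketal is not reduced directly with a silane and a Lewis acid, because axial hydride delivery to the bicyclic oxocarbenium ion (anti to the axial Cc–H) would be expected to give the trans A/B fusion; ring A is therefore opened, Cb is set on the monocyclic ketone, and the ring is reclosed through oxygen.

Step 1
Reactants: 1 4-hydroxy-1-methylquinolin-2(1H)-one; 2 3-methylbut-2-enal (prenal)
Product: 4 N-methylflindersine (2,2,6-trimethyl-2H-pyrano[3,2-c]quinolin-5(6H)-one), via E-oxadiene 3 (not isolated)
Conditions: ethylenediammonium diacetate (10 mol%), PhMe, 100 °C; one large batch, divided into two portions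
Reagents that add atoms: none
Why: Domino Knoevenagel condensation/oxa-6π electrocyclization: reversible amine-mediated condensation at the nucleophilic C3 of the vinylogous acid 1 funnels the material through the E-configured alkylidene dione 3 (isobutenyl syn to the C4 carbonyl), a 1-oxatriene that closes thermally to the 2H-pyran (the standard pyranoquinolone annulation), and no stereocentre is created.

Step 2
Reactants: 4 N-methylflindersine (first portion)
Product: 5 racemic cis-3,4-epoxide of N-methylflindersine
Conditions: dimethyldioxirane (1.2 equiv, acetone solution), CH2Cl2, 0 °C; evaporate, use crude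
Reagents that add atoms: dimethyldioxirane, CC1(C)OO1
Why: Prilezhaev-type epoxidation with a neutral dioxirane: the electron-rich chromene-like C3=C4 bond is the only non-aromatic alkene, and the acid-free, volatile reagent lets the ionization-prone epoxide be obtained by simple evaporation; its two racemic stereocentres are erased in step 3.

Step 3
Reactants: 5 racemic cis-3,4-epoxide
Product: 6 2,2,6-trimethyl-2H-pyrano[3,2-c]quinoline-3,5(4H,6H)-dione (the 3-ketone half, achiral)
Conditions: BF3·OEt2 (20 mol%), CH2Cl2, −78 to −20 °C; handled under argon
Reagents that add atoms: none
Why: Meinwald rearrangement: the Lewis acid opens the epoxide at C4 to a cation stabilized by the 4-oxyquinolone system, and 1,2-hydride shift from C3 (or loss of the C3 proton to the same enol) can only give the 3-ketone because C2 is quaternary, as in the known conversion of 2,2-dimethylchromene oxides into chroman-3-ones.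

Step 4
Reactants: 6 3-ketone half; 4 N-methylflindersine (second portion, 1.5 equiv)
Product: 9 cis-fused hemiketal of the Michael adduct (Ca R; Cb S; Cc S), via Z-oxadiene 7 (not isolated), via keto adduct 8 (not isolated)
Conditions: 3,3'-bis(2,4,6-triisopropylphenyl)-1,1'-binaphthyl-2,2'-diyl hydrogen phosphate (10 mol%; antipode chosen for the R configuration at Ca), PhMe, 50 °C, argon
Reagents that add atoms: none
Why: Proposed new method: the phosphoric acid, bound to the lactam carbonyl of 4, should promote reversible heterolytic opening of the O–CMe2 bond (the acid-assisted reverse of an oxa-6π closure), and rotation about the C3A–Ca bond of the O-protonated open form, where that bond is nearly single, lets the oxadiene be released as the Z isomer 7 with isobutenyl anti to C4A=O and not in the geometry that would merely reclose; the same phosphate then bridges the C4A carbonyl of 7 and the enol OH of 6 while the enol carbon C4 (the future Cc) adds to Ca to give 8, after which the regenerated 4-OH of 8 adds to the Cb ketone. Precedent exists only for the two halves of this event, namely chiral BINOL-phosphate catalysed Michael addition/cyclization of ketone and 1,3-dicarbonyl enols to ortho-quinone methides generated in situ, and the thermal or acid-promoted valence isomerization of flindersine-type 2H-pyrans to their dienone forms; a 2H-pyran serving as the quinone methide precursor under asymmetric acid catalysis has not been shown. Ring A is closed by 6-exo-trig hemiketalization, which also traps the adduct and drains the unfavourable pyran/oxadiene equilibrium. Ca (R) is set by the catalyst through enantioface selection on the oxadiene; Cc (S) by approach of the cyclic enol with ring B exo and the enol OH endo to the Z-oxadiene, which places isobutenyl trans to C3B and is reinforced by acid-mediated equilibration at the enolizable Cc; the hemiketal carbon Cb by suprafacial O/C delivery across the ring B enol (cis fusion), this centre being erased in step 5. The step needs 1,4- and not 1,6-addition, a single enol of 6, and cross- not homo-coupling of 4: the CMe2 terminus of 7 is tertiary and only the 1,4-adduct can be trapped as a six-membered hemiketal, C2 of 6 is quaternary so only the C3–C4 enol exists, and that enol is far more nucleophilic at carbon than the pyran alkene of 4.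

Step 5
Reactants: 9 cis-fused hemiketal
Product: 11 cis-3-hydroxy-4-substituted pyranoquinolone with free 4-hydroxyquinolone A (Ca R; Cb S; Cc S), via sodium quinolonate 10 (not isolated)
Conditions: NaH (1.05 equiv), THF, 0 °C; then LiBH(s-Bu)3 (L-Selectride, 1.5 equiv), −78 to −40 °C; aq NH4Cl work-up (no strong acid, which could add the 4-OH across the isobutenyl alkene)
Reagents that add atoms: none
Why: Ring-chain opening then diastereoselective hydride reduction: one equivalent of base turns the hemiketal into the ring-opened 4-oxidoquinolone ketone 10, and the bulky trialkylborohydride attacks the ring B carbonyl anti to the large Cc substituent (held pseudoaxial by the peri lactam carbonyl; Felkin-type steric approach control), which sets Cb as (S) with OH cis to the side chain, while the cold, non-equilibrating conditions leave the enolizable Cc and Ca untouched.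

Step 6
Reactants: 11 cis alcohol with free 4-hydroxyquinolone A
Product: 12 4-tosyloxyquinolone A alcohol (Ca R; Cb S; Cc S)
Conditions: TsCl (1.1 equiv), Et3N, CH2Cl2, 0 °C
Reagents that add atoms: p-toluenesulfonyl chloride, Cc1ccc(cc1)S(=O)(=O)Cl
Why: Chemoselective O-sulfonylation: triethylamine ionizes only the acidic enolic 4-OH (a vinylogous carboxylic acid), which is tosylated as 4-hydroxy-2-quinolones routinely are, whereas the neutral secondary alcohol between CMe2 and Cc is too hindered to react without a nucleophilic catalyst; no stereocentre is involved.

Step 7
Reactants: 12 4-tosyloxyquinolone A alcohol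
Product: 13 target CNP0107253.2 (Ca R; Cb S; Cc S)
Conditions: NaH (1.2 equiv), THF/DMF, 0 °C to rt
Reagents that add atoms: none
Why: Intramolecular SNAr (addition-elimination): the Cb alkoxide adds 6-endo-trig to C4A, the beta carbon of the vinylogous acyl sulfonate, and tosylate is expelled, closing ring A as the aryl ether; because the new bond is O–C4A and the Cb–O bond is never broken, Cb keeps its (S) configuration and the cis A/B fusion follows.

Compound list
1 | 4-hydroxy-1-methylquinolin-2(1H)-one | Cn1c(=O)cc(O)c2ccccc21 | starting material
2 | 3-methylbut-2-enal (prenal) | CC(C)=CC=O | starting material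
3 | (E)-1-methyl-3-(3-methylbut-2-en-1-ylidene)quinoline-2,4(1H,3H)-dione (E-oxadiene; isobutenyl syn to the C4 ketone, the geometry that electrocyclizes) | CC(C)=C/C=C1/C(=O)N(C)c2ccccc2C1=O | intermediate
4 | N-methylflindersine, 2,2,6-trimethyl-2H-pyrano[3,2-c]quinolin-5(6H)-one | CC1(C)C=Cc2c(O1)c1ccccc1n(C)c2=O | intermediate
5 | 3,4-epoxy-2,2,6-trimethyl-3,4-dihydro-2H-pyrano[3,2-c]quinolin-5(6H)-one (cis-fused oxirane, racemic; one enantiomer drawn) | CC1(C)Oc2c([C@H]3O[C@H]31)c(=O)n(C)c1ccccc21 | intermediate
6 | 2,2,6-trimethyl-2H-pyrano[3,2-c]quinoline-3,5(4H,6H)-dione | CC1(C)Oc2c(CC1=O)c(=O)n(C)c1ccccc21 | intermediate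
7 | (Z)-1-methyl-3-(3-methylbut-2-en-1-ylidene)quinoline-2,4(1H,3H)-dione (Z-oxadiene; isobutenyl anti to the C4 ketone, the heterodiene geometry) | CC(C)=C/C=C1\C(=O)N(C)c2ccccc2C1=O | intermediate
8 | keto adduct: (4S)-4-[(1R)-1-(4-hydroxy-1-methyl-2-oxo-1,2-dihydroquinolin-3-yl)-3-methylbut-2-en-1-yl]-2,2,6-trimethyl-2H-pyrano[3,2-c]quinoline-3,5(4H,6H)-dione | CC(C)=C[C@@H](c1c(O)c2ccccc2n(C)c1=O)[C@H]1c2c(c3ccccc3n(C)c2=O)OC(C)(C)C1=O | intermediate
9 | cis-fused hemiketal of 8: ring A closed by the 4-oxygen of quinolone A on Cb, which carries OH cis to the Cc–H (Ca R, Cb S, Cc S); isobutenyl trans to C3B | CC(C)=C[C@H]1c2c(c3ccccc3n(C)c2=O)O[C@@]2(O)[C@@H]1c1c(c3ccccc3n(C)c1=O)OC2(C)C | intermediate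
10 | sodium salt of keto adduct 8 (sodium 4-oxidoquinolone A, ring B ketone free) | CC(C)=C[C@@H](c1c([O-])c2ccccc2n(C)c1=O)[C@H]1c2c(c3ccccc3n(C)c2=O)OC(C)(C)C1=O.[Na+] | intermediate
11 | (3S,4S)-3-hydroxy-4-[(1R)-1-(4-hydroxy-1-methyl-2-oxo-1,2-dihydroquinolin-3-yl)-3-methylbut-2-en-1-yl]-2,2,6-trimethyl-3,4-dihydro-2H-pyrano[3,2-c]quinolin-5(6H)-one (3,4-cis) | CC(C)=C[C@@H](c1c(O)c2ccccc2n(C)c1=O)[C@H]1c2c(c3ccccc3n(C)c2=O)OC(C)(C)[C@H]1O | intermediate
12 | 3-{(1R)-1-[(3S,4S)-3-hydroxy-2,2,6-trimethyl-5-oxo-3,4,5,6-tetrahydro-2H-pyrano[3,2-c]quinolin-4-yl]-3-methylbut-2-en-1-yl}-1-methyl-2-oxo-1,2-dihydroquinolin-4-yl 4-methylbenzenesulfonate | CC(C)=C[C@@H](c1c(OS(=O)(=O)c2ccc(C)cc2)c2ccccc2n(C)c1=O)[C@H]1c2c(c3ccccc3n(C)c2=O)OC(C)(C)[C@H]1O | intermediate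
13 | CNP0107253.2: bis(pyranoquinolone) with cis-fused rings A and B; Ca (R) bears 2-methylprop-1-enyl trans to C3B, Cb (S) is the OCH beside CMe2, Cc (S) is the CH on C3B | CC(C)=C[C@H]1c2c(c3ccccc3n(C)c2=O)O[C@H]2[C@@H]1c1c(c3ccccc3n(C)c1=O)OC2(C)C | target

Total step count: 7. Longest linear sequence: 7 steps (1 and 2 to 4, then 5, 6, 9, 11, 12, 13); the only convergence is the second portion of 4 entering at step 4.

Steps most likely to fail

Step 4. The process at risk is threefold: too little oxadiene may be released from the pyran by a weak chiral acid at a temperature where the catalyst still discriminates; the phosphate may fail to differentiate the faces of this doubly acylated oxadiene; or 1,6-addition may intrude. The fallback uses known chemistry, sets out from 1, 2 and 6, and rejoins the route at 9. The oxadiene is produced the established way, by amine-salt catalysed Knoevenagel condensation of 1 with 2 (ethylenediammonium diacetate, PhMe, 60–80 °C), now in the presence of ketone 6. A Tietze-type domino Knoevenagel/Michael/hemiketalization (formal hetero-Diels–Alder of an alkylidene-1,3-dicarbonyl with an enol) then intercepts it in its reactive Z form 7, before or after reversible closure of its E form 3 to 4. Without a chiral catalyst the keto adduct 8 should form together with its mirror image, ent-keto adduct F1, and these close to hemiketal 9 and its mirror image, ent-hemiketal F2. The relative configuration still rests on the exo approach and on equilibration at Cc. The racemate is resolved by preparative chromatography on a chiral stationary phase (amylose or cellulose carbamate type), and 9 re-enters at step 5.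

Step 5. The process at risk is poor or reversed facial selectivity of hydride delivery, should the Cc side chain sit pseudoequatorial so that axial attack syn to it wins, together with base-induced epimerization at Cc. The fallback sets out from 9 and returns at 13, and uses the unwanted selectivity instead of fighting it. Hemiketal 9 is reduced under whichever conditions give the Cb epimer most cleanly (NaBH4, MeOH/THF, −20 °C as first choice, through keto form 8) to the trans alcohol F3. F3 is closed by intramolecular Mitsunobu etherification (PPh3, DIAD, THF, 0 °C to rt): the acidic 4-OH of quinolone A displaces the activated Cb oxygen with inversion. This forms the O–Cb bond in place of the O–C4A bond, gives the same cis-fused ring A directly, and bypasses 11 and 12.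

Step 7. The process at risk is transfer of the sulfonyl group from the quinolone oxygen to the alkoxide by attack at sulfur, or sluggish addition at the hindered, electron-rich C4A. The fallback runs from 12 to 13 by a different bond-forming mechanism: palladium-catalysed intramolecular C–O coupling of the vinylogous acyl tosylate with the secondary alcohol (Pd(OAc)2, 2-(di-tert-butylphosphino)-1,1'-binaphthyl, K3PO4, PhMe, 80 °C). Oxidative addition of zerovalent palladium into the C4A–OTs bond precedes alkoxide coordination and C–O reductive elimination, so no free alkoxide meets the sulfonate. The Cb–O bond is again untouched, Cb is retained, and no compound outside the list is made (F0).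

Further compounds
F1 | step 4 | ent-keto adduct (mirror image of 8) | CC(C)=C[C@H](c1c(O)c2ccccc2n(C)c1=O)[C@@H]1c2c(c3ccccc3n(C)c2=O)OC(C)(C)C1=O
F2 | step 4 | ent-hemiketal (mirror image of 9) | CC(C)=C[C@@H]1c2c(c3ccccc3n(C)c2=O)O[C@]2(O)[C@H]1c1c(c3ccccc3n(C)c1=O)OC2(C)C
F3 | step 5 | trans alcohol (Cb epimer of 11; Ca R, Cb R, Cc S) | CC(C)=C[C@@H](c1c(O)c2ccccc2n(C)c1=O)[C@H]1c2c(c3ccccc3n(C)c2=O)OC(C)(C)[C@@H]1O
F0 | step 7 | none | none
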